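The numbers in the tables were computed on assumed constants; scatter was added.

The reckoning is staked on substrate, and on the later stretch of its curve rather than its start.

| flask | substrate | remark | time |
|---|---|---|---|
| north-west | 0.28 M | run made earlier |  |
| south-east | 0.44 M | run made earlier |  |
| amber | 0.20 M |  | 2.0 min |
| teal | 0.20 M |  | 4.0 min |

| run | time / s | substrate / % | target / % | over-reaction product / % | intermediate / % |
|---|---|---|---|---|---|
| north-west | 20.0 | 94.2 | 0.7 | 0 | 4.3 |
| north-west | 40.0 | 88.2 | 3.9 | 0 | 8.1 |
| north-west | 60.0 | 82.8 | 7.6 | 0.1 | 10.3 |
| north-west | 80.0 | 79.1 | 10.3 | 0 | 10.0 |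
| north-west | 90.0 | 77.0 | 12.1 | 0.2 | 10.4 |
| south-east | 20.0 | 94.0 | 1.2 | 0.1 | 4.6 |
| south-east | 40.0 | 89.1 | 3.8 | 0 | 7.9 |
| south-east | 60.0 | 83.0 | 6.6 | 0.3 | 10.0 |
| south-east | 80.0 | 79.2 | 10.7 | 0.1 | 10.5 |
| south-east | 90.0 | 76.9 | 12.3 | 0 | 10.0 |

(scatter of a reading: 0.3 percentage points)

* which of these there is most of at the end, counted by the substrate in it, amber (substrate / over-reaction product / target / intermediate)
* which of these there is most of at the end, counted by the substrate in it, teal (substrate / over-reaction product / target / intermediate)
* the largest of these amounts at the end, in percent of the substrate charged, amber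
* the largest of these amounts at the end, in percent of the substrate charged, teal

- a reading or a percentage of target counts all its forms, free or not

In the first instants of the north-west run, substrate turns into intermediate and target lags: at 20.0 s intermediate reads 4.3% and target 0.7%. In the middle, intermediate approaches a level, a quasi-steady state: from 40.0 s to 90.0 s it goes from 8.1% to 10.4%, while target goes from 3.9% to 12.1%. Over-reaction product in the north-west run reads 0.2% at 90.0 s. The south-east run, at 0.44 M, ends at 76.9% substrate against 77.0% for the north-west run at 0.28 M, a gap inside the scatter, so the percentages are carried over to 0.20 M, below both runs.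

For the end, the curve is replaced by its mean: 0.170 min⁻¹ is the late decay constant, the fractional loss of substrate per unit time from 40.0 s to 90.0 s, both runs pooled. From the pooled 77.0% at 90.0 s, it gives 70.7% for amber and 50.3% for teal. The error of that replacement is sized with the steeper constant of the first 40.0 s, 0.181 min⁻¹, which puts teal at 49.0%, and that is 1.3 percentage points lower. With intermediate held at its pooled last reading, teal's target and over-reaction product together come to 39.5%, less than its substrate, and amber's non-substrate share is 29.3%. This reckoning therefore names substrate in both flasks.

The forecast gives substrate at 70.5% for amber and substrate at 52.5% for teal: “Substrate remains the largest in both.” For teal, the reckoning here runs lower than the forecast.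

Amber holds substrate at 70.7%, and teal holds substrate at 51.2%.

    substrate ⇌ intermediate (K = 0.950, k = 0.00323 s⁻¹)
    intermediate → target (k = 0.0192 s⁻¹)
    crystals ⇌ target, rate k3*(cs3 - [target]) while solid is left; crystals form when [target] > cs3 (solubility = 3.60 mM, k = 1.25 s⁻¹)
    target → over-reaction product (k = 0.00103 s⁻¹)

The figure reckoned with the late decay constant lies 0.90 points under teal's substrate, while teal's target, 40.2%, counts 38.2% of crystals, which shift that substrate by nothing. The neighbouring flask is teal left until 15 min. The same constant, carried from 90.0 s, gives it 7.76% substrate. That flask holds 8.73% substrate, and its largest amount is now target, at 88.1%.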